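**Retrosynthetic overview**
- The target comes from its bis-silyl ether by fluoride, and that from an (S)-2H-chromene-3-carbaldehyde by rhodium-mediated loss of the C3 formyl carbon.
- The strategy rests on ring B (the 2H-pyran): its O1–C2 and C3–C4 bonds join a salicylaldehyde unit (ring A, O1, C4) to the β-methyl enal terminus (C2 with its methyl, C3, chain) of a C35 polyprenal. Both bonds and the C2 stereocentre are made in one amine-catalysed annulation.
- The polyprenal comes by MnO2 oxidation from a C35 allylic alcohol, whose hydroxymethyl-branched E-alkene is set by a Wittig reaction of a C22 aldehyde with an α-homogeranyl ester ylide.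
- The C22 aldehyde comes from geranylgeraniol (silylation, oxidation of the terminal E-methyl, bromide, cyanomethylation, reduction); the ylide comes from geranyl bromide (one-carbon homologation to homogeranyl iodide) and ethyl (triphenylphosphoranylidene)acetate.
- Ring order: ring A is bought with the salicylaldehyde; ring B is the only ring formed, in the key step.

Key step: step 15

Assumption: the usual shielding model for an E-iminium ion of a diarylprolinol silyl ether points to the (R)-catalyst for the 2S product; if a model reaction shows the opposite sense, the (S)-catalyst is used.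

Step 1
Reactants: 1 (2E,6E,10E)-geranylgeraniol
Product: 2 (2E,6E,10E)-geranylgeranyl tert-butyldimethylsilyl ether
Conditions: TBSCl, imidazole, DMF, 0 °C → rt
Reagents that add atoms: tert-butyldimethylsilyl chloride CC(C)(C)[Si](C)(C)Cl
Why: Imidazole-assisted silylation of an unhindered primary allylic alcohol is routine and masks C1 for the chain-building steps.

Step 2
Reactants: 2 (2E,6E,10E)-geranylgeranyl tert-butyldimethylsilyl ether
Product: 3 (2E,6E,10E,14E)-16-(tert-butyldimethylsilyloxy)-2,6,10,14-tetramethylhexadeca-2,6,10,14-tetraen-1-ol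
Conditions: SeO2 (0.1 equiv), tBuOOH (3 equiv), salicylic acid (0.1 equiv), CH2Cl2, 0 °C → rt; then NaBH4, EtOH, 0 °C
Reagents that add atoms: tert-butyl hydroperoxide CC(C)(C)OO (oxygen relayed through catalytic SeO2, O=[Se]=O)
Why: Riley-type allylic oxidation (ene reaction, then [2,3]-sigmatropic shift) should attack the terminal gem-dimethyl alkene at the methyl group trans to the chain, which fixes the new terminal alkene as E; the borohydride treatment returns any over-oxidised enal to 3.

Step 3
Reactants: 3 (2E,6E,10E,14E)-16-(tert-butyldimethylsilyloxy)-2,6,10,14-tetramethylhexadeca-2,6,10,14-tetraen-1-ol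
Product: 5 (2E,6E,10E,14E)-16-bromo-1-(tert-butyldimethylsilyloxy)-3,7,11,15-tetramethylhexadeca-2,6,10,14-tetraene, via allylic mesylate 4 (not isolated)
Conditions: MsCl, Et3N, THF, −45 °C; then LiBr, THF, −45 → 0 °C
Reagents that add atoms: lithium bromide [Li+].[Br-]; methanesulfonyl chloride CS(=O)(=O)Cl (its atoms stay only in 4)
Why: Mesylation followed by Finkelstein-type SN2 displacement with bromide converts primary allylic alcohols of polyprenyl chains to bromides without allylic transposition or loss of the silyl ether.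

Step 4
Reactants: 5 (2E,6E,10E,14E)-16-bromo-1-(tert-butyldimethylsilyloxy)-3,7,11,15-tetramethylhexadeca-2,6,10,14-tetraene
Product: 6 (4E,8E,12E,16E)-18-(tert-butyldimethylsilyloxy)-4,8,12,16-tetramethyloctadeca-4,8,12,16-tetraenenitrile
Conditions: MeCN, n-BuLi, THF, −78 °C; then 5, −78 → −20 °C
Reagents that add atoms: acetonitrile CC#N
Why: SN2 alkylation of lithioacetonitrile at the unhindered primary allylic carbon adds the two carbons needed, the SN2' position being a more hindered trisubstituted alkene carbon.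

Step 5
Reactants: 6 (4E,8E,12E,16E)-18-(tert-butyldimethylsilyloxy)-4,8,12,16-tetramethyloctadeca-4,8,12,16-tetraenenitrile
Product: 8 (4E,8E,12E,16E)-18-(tert-butyldimethylsilyloxy)-4,8,12,16-tetramethyloctadeca-4,8,12,16-tetraenal, via aluminium aldimide 7 (not isolated)
Conditions: iBu2AlH (1.3 equiv), CH2Cl2, −78 °C; then aq. tartaric acid, 0 °C
Reagents that add atoms: water O
Why: Partial reduction of a nitrile by iBu2AlH stops at the N-aluminio aldimine, which mild aqueous acid hydrolyses to the aldehyde without touching the silyl ether.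

Step 6
Reactants: 9 geranyl bromide
Product: 10 homogeranyl phenyl sulfide, [(3E)-4,8-dimethylnona-3,7-dien-1-yl](phenyl)sulfane
Conditions: PhSMe, n-BuLi, DABCO, THF, 0 °C; then 9, −78 °C → rt
Reagents that add atoms: thioanisole CSc1ccccc1
Why: SN2 alkylation of (phenylthio)methyllithium by the primary allylic bromide is an established one-carbon homologation that keeps the E-alkene.

Step 7
Reactants: 10 homogeranyl phenyl sulfide
Product: 12 homogeranyl iodide (3E)-1-iodo-4,8-dimethylnona-3,7-diene, via sulfonium iodide 11 (not isolated)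
Conditions: MeI (excess), NaI, DMF, 70 °C
Reagents that add atoms: methyl iodide CI (supplies the iodide; NaI, [Na+].[I-], keeps the iodide concentration high)
Why: S-methylation gives a sulfonium salt whose primary carbon is displaced by iodide (SN2) with thioanisole as leaving group, a known route from homoallylic sulfides to iodides.

Step 8
Reactants: 12 homogeranyl iodide; 13 ethyl (triphenylphosphoranylidene)acetate
Product: 15 ethyl (5E)-6,10-dimethyl-2-(triphenylphosphoranylidene)undeca-5,9-dienoate, via phosphonium iodide 14 (not isolated)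
Conditions: MeCN, 80 °C, 48 h; then 1 M NaOH, CH2Cl2, rt
Reagents that add atoms: none
Why: C-alkylation of a stabilised phosphorus ylide by a primary iodide (SN2) followed by deprotonation of the phosphonium salt is the standard entry to α-alkylated ester ylides.

Step 9
Reactants: 8 (4E,8E,12E,16E)-18-(tert-butyldimethylsilyloxy)-4,8,12,16-tetramethyloctadeca-4,8,12,16-tetraenal; 15 ethyl (5E)-6,10-dimethyl-2-(triphenylphosphoranylidene)undeca-5,9-dienoate
Product: 16 ethyl (2E,6E,10E,14E,18E)-20-(tert-butyldimethylsilyloxy)-2-[(3E)-4,8-dimethylnona-3,7-dien-1-yl]-6,10,14,18-tetramethylicosa-2,6,10,14,18-pentaenoate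
Conditions: toluene, 70 °C
Reagents that add atoms: none
Why: Wittig olefination of an unbranched aldehyde with an α-substituted stabilised ylide should place the aldehyde residue trans to the ester, which gives the 2E-enoate and so the required geometry of the branched alkene.

Step 10
Reactants: 16 ethyl (2E,6E,10E,14E,18E)-20-(tert-butyldimethylsilyloxy)-2-[(3E)-4,8-dimethylnona-3,7-dien-1-yl]-6,10,14,18-tetramethylicosa-2,6,10,14,18-pentaenoate
Product: 17 (2E,6E,10E,14E,18E)-20-(tert-butyldimethylsilyloxy)-2-[(3E)-4,8-dimethylnona-3,7-dien-1-yl]-6,10,14,18-tetramethylicosa-2,6,10,14,18-pentaen-1-ol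
Conditions: iBu2AlH (2.5 equiv), CH2Cl2, −78 → −20 °C; aq. KNaC4H4O6 (potassium sodium tartrate)
Reagents that add atoms: none
Why: 1,2-Reduction of an α,β-unsaturated ester by iBu2AlH gives the allylic alcohol with the alkene geometry unchanged.

Step 11
Reactants: 17 (2E,6E,10E,14E,18E)-20-(tert-butyldimethylsilyloxy)-2-[(3E)-4,8-dimethylnona-3,7-dien-1-yl]-6,10,14,18-tetramethylicosa-2,6,10,14,18-pentaen-1-ol
Product: 18 (2E,6E,10E,14E,18E,22E)-1-(tert-butyldimethylsilyloxy)-19-[(tert-butyldiphenylsilyloxy)methyl]-3,7,11,15,23,27-hexamethyloctacosa-2,6,10,14,18,22,26-heptaene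
Conditions: TBDPSCl, imidazole, DMF, rt
Reagents that add atoms: tert-butyldiphenylsilyl chloride CC(C)(C)[Si](Cl)(c1ccccc1)c1ccccc1
Why: Silylation of the primary allylic alcohol with the more acid-stable tert-butyldiphenylsilyl group makes the two silyl ethers distinguishable in the next step.

Step 12
Reactants: 18 (2E,6E,10E,14E,18E,22E)-1-(tert-butyldimethylsilyloxy)-19-[(tert-butyldiphenylsilyloxy)methyl]-3,7,11,15,23,27-hexamethyloctacosa-2,6,10,14,18,22,26-heptaene
Product: 19 (2E,6E,10E,14E,18E,22E)-19-[(tert-butyldiphenylsilyloxy)methyl]-3,7,11,15,23,27-hexamethyloctacosa-2,6,10,14,18,22,26-heptaen-1-ol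
Conditions: PPTS (0.2 equiv), EtOH, rt
Reagents that add atoms: none
Why: Acid-catalysed ethanolysis cleaves a primary tert-butyldimethylsilyl ether far faster than a tert-butyldiphenylsilyl ether, so only C1 should be freed.

Step 13
Reactants: 19 (2E,6E,10E,14E,18E,22E)-19-[(tert-butyldiphenylsilyloxy)methyl]-3,7,11,15,23,27-hexamethyloctacosa-2,6,10,14,18,22,26-heptaen-1-ol
Product: 20 (2E,6E,10E,14E,18E,22E)-19-[(tert-butyldiphenylsilyloxy)methyl]-3,7,11,15,23,27-hexamethyloctacosa-2,6,10,14,18,22,26-heptaenal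
Conditions: MnO2 (activated, 20 equiv), CH2Cl2, rt
Reagents that add atoms: none
Why: MnO2 oxidises allylic alcohols to enals chemoselectively and should keep the 2E geometry.

Step 14
Reactants: 21 2,5-dihydroxybenzaldehyde
Product: 22 5-(tert-butyldimethylsilyloxy)-2-hydroxybenzaldehyde
Conditions: TBSCl (1.05 equiv), imidazole, CH2Cl2, 0 °C
Reagents that add atoms: tert-butyldimethylsilyl chloride CC(C)(C)[Si](C)(C)Cl
Why: Regioselective silylation is expected at the 5-hydroxyl, because the 2-hydroxyl is tied up in a hydrogen bond to the formyl group and is the less nucleophilic of the two.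

Step 15
Reactants: 20 (2E,6E,10E,14E,18E,22E)-19-[(tert-butyldiphenylsilyloxy)methyl]-3,7,11,15,23,27-hexamethyloctacosa-2,6,10,14,18,22,26-heptaenal; 22 5-(tert-butyldimethylsilyloxy)-2-hydroxybenzaldehyde
Product: 23 (2S)-6-(tert-butyldimethylsilyloxy)-2-methyl-2-[(3E,7E,11E,15E,19E)-16-[(tert-butyldiphenylsilyloxy)methyl]-4,8,12,20,24-pentamethylpentacosa-3,7,11,15,19,23-hexaen-1-yl]-2H-chromene-3-carbaldehyde
Conditions: (R)-2-[diphenyl(triethylsilyloxy)methyl]pyrrolidine (30 mol%), 2-nitrobenzoic acid (30 mol%), 4 Å molecular sieves, toluene, 0 °C → rt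
Reagents that add atoms: none
Why: The amine condenses with enal 20 to an iminium ion that equilibrates with its dienamine; bond formation from the enal α-carbon to the formyl carbon of 22 (C3–C4) and addition of the phenol oxygen to the β-carbon (O1–C2) lead, in whichever order they occur, to a catalyst-bound 4-hydroxychroman-3-carbaldehyde that loses water irreversibly and is hydrolysed to 23. The closest known reactions are the amine- or base-mediated domino oxa-Michael/aldol condensation of salicylaldehydes with enals (3-methylbut-2-enal among them) and the diarylprolinol-silyl-ether-catalysed aldol/oxa-Michael domino of a β-methyl long-chain enal. Ring B closes by a 6-endo-trig oxa-Michael addition if the C–C bond forms first and by a 6-(enolexo)-exo-trig aldol addition if the C–O bond forms first. The C2 stereocentre arises in the C–O bond formation and is controlled by the diphenyl(silyloxy)methyl group of the catalyst, which blocks one face of the E-iminium ion so that oxygen adds to the open face; because the oxygen addition is reversible, the ratio is locked only at the dehydration. The step needs C–C bond formation at the α-carbon and not at the γ-methyl group, and facial discrimination at a fully substituted carbon: dehydration to the conjugated chromene aldehyde is a drain open only to the α-adduct, the hydrogen-bonded ortho-phenol is delivered intramolecularly, and the unlike β-substituents (methyl against a long CH2 chain) favour the 2E-iminium ion although E and Z forms interconvert through the dienamine. The level of enantioselectivity at this quaternary centre is the open question of the route.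

Step 16
Reactants: 23 (2S)-6-(tert-butyldimethylsilyloxy)-2-methyl-2-[(3E,7E,11E,15E,19E)-16-[(tert-butyldiphenylsilyloxy)methyl]-4,8,12,20,24-pentamethylpentacosa-3,7,11,15,19,23-hexaen-1-yl]-2H-chromene-3-carbaldehyde
Product: 24 (2S)-6-(tert-butyldimethylsilyloxy)-2-methyl-2-[(3E,7E,11E,15E,19E)-16-[(tert-butyldiphenylsilyloxy)methyl]-4,8,12,20,24-pentamethylpentacosa-3,7,11,15,19,23-hexaen-1-yl]-2H-chromene
Conditions: RhCl(PPh3)3 (1.1 equiv), degassed toluene, 80–100 °C (lowest temperature that gives conversion)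
Reagents that add atoms: none
Why: Tsuji–Wilkinson decarbonylation (oxidative addition of the formyl C–H bond, CO extrusion, reductive elimination) replaces the formyl group on the sp2 carbon C3 by hydrogen without involving the C2 stereocentre, and stoichiometric rhodium avoids the much higher temperature that catalytic turnover needs.

Step 17
Reactants: 24 (2S)-6-(tert-butyldimethylsilyloxy)-2-methyl-2-[(3E,7E,11E,15E,19E)-16-[(tert-butyldiphenylsilyloxy)methyl]-4,8,12,20,24-pentamethylpentacosa-3,7,11,15,19,23-hexaen-1-yl]-2H-chromene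
Product: 25 (2S)-2-[(3E,7E,11E,15E,19E)-16-(hydroxymethyl)-4,8,12,20,24-pentamethylpentacosa-3,7,11,15,19,23-hexaen-1-yl]-2-methyl-2H-chromen-6-ol (CNP0017559.1)
Conditions: Bu4NF (3 equiv), THF, 0 °C → rt
Reagents that add atoms: none
Why: Fluoride-mediated desilylation removes the aryl and the allylic silyl ether in one operation and leaves the chromene, the alkenes and the stereocentre untouched.

**Compound list**
1 | (2E,6E,10E)-geranylgeraniol | CC(C)=CCC/C(C)=C/CC/C(C)=C/CC/C(C)=C/CO | starting material
2 | (2E,6E,10E)-geranylgeranyl tert-butyldimethylsilyl ether | CC(C)=CCC/C(C)=C/CC/C(C)=C/CC/C(C)=C/CO[Si](C)(C)C(C)(C)C | intermediate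
3 | (2E,6E,10E,14E)-16-(tert-butyldimethylsilyloxy)-2,6,10,14-tetramethylhexadeca-2,6,10,14-tetraen-1-ol | OC/C(C)=C/CC/C(C)=C/CC/C(C)=C/CC/C(C)=C/CO[Si](C)(C)C(C)(C)C | intermediate
4 | methanesulfonate of 3 (allylic mesylate) | CS(=O)(=O)OC/C(C)=C/CC/C(C)=C/CC/C(C)=C/CC/C(C)=C/CO[Si](C)(C)C(C)(C)C | intermediate (not isolated)
5 | (2E,6E,10E,14E)-16-bromo-1-(tert-butyldimethylsilyloxy)-3,7,11,15-tetramethylhexadeca-2,6,10,14-tetraene | BrC/C(C)=C/CC/C(C)=C/CC/C(C)=C/CC/C(C)=C/CO[Si](C)(C)C(C)(C)C | intermediate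
6 | (4E,8E,12E,16E)-18-(tert-butyldimethylsilyloxy)-4,8,12,16-tetramethyloctadeca-4,8,12,16-tetraenenitrile | N#CCC/C(C)=C/CC/C(C)=C/CC/C(C)=C/CC/C(C)=C/CO[Si](C)(C)C(C)(C)C | intermediate
7 | N-(diisobutylaluminio) aldimine of 8 (aluminium aldimide) | CC(C)C[Al](CC(C)C)N=CCC/C(C)=C/CC/C(C)=C/CC/C(C)=C/CC/C(C)=C/CO[Si](C)(C)C(C)(C)C | intermediate (not isolated)
8 | (4E,8E,12E,16E)-18-(tert-butyldimethylsilyloxy)-4,8,12,16-tetramethyloctadeca-4,8,12,16-tetraenal | O=CCC/C(C)=C/CC/C(C)=C/CC/C(C)=C/CC/C(C)=C/CO[Si](C)(C)C(C)(C)C | intermediate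
9 | geranyl bromide, (2E)-1-bromo-3,7-dimethylocta-2,6-diene | CC(C)=CCC/C(C)=C/CBr | starting material
10 | homogeranyl phenyl sulfide, [(3E)-4,8-dimethylnona-3,7-dien-1-yl](phenyl)sulfane | CC(C)=CCC/C(C)=C/CCSc1ccccc1 | intermediate
11 | [(3E)-4,8-dimethylnona-3,7-dien-1-yl](methyl)phenylsulfonium iodide | CC(C)=CCC/C(C)=C/CC[S+](C)c1ccccc1.[I-] | intermediate (not isolated)
12 | homogeranyl iodide, (3E)-1-iodo-4,8-dimethylnona-3,7-diene | CC(C)=CCC/C(C)=C/CCI | intermediate
13 | ethyl (triphenylphosphoranylidene)acetate | CCOC(=O)C=P(c1ccccc1)(c1ccccc1)c1ccccc1 | starting material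
14 | [(5E)-1-ethoxy-6,10-dimethyl-1-oxoundeca-5,9-dien-2-yl]triphenylphosphonium iodide | CC(C)=CCC/C(C)=C/CCC(C(=O)OCC)[P+](c1ccccc1)(c1ccccc1)c1ccccc1.[I-] | intermediate (not isolated)
15 | ethyl (5E)-6,10-dimethyl-2-(triphenylphosphoranylidene)undeca-5,9-dienoate | CC(C)=CCC/C(C)=C/CCC(C(=O)OCC)=P(c1ccccc1)(c1ccccc1)c1ccccc1 | intermediate
16 | ethyl (2E,6E,10E,14E,18E)-20-(tert-butyldimethylsilyloxy)-2-[(3E)-4,8-dimethylnona-3,7-dien-1-yl]-6,10,14,18-tetramethylicosa-2,6,10,14,18-pentaenoate | CC(C)=CCC/C(C)=C/CC/C(=C\CC/C(C)=C/CC/C(C)=C/CC/C(C)=C/CC/C(C)=C/CO[Si](C)(C)C(C)(C)C)C(=O)OCC | intermediate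
17 | (2E,6E,10E,14E,18E)-20-(tert-butyldimethylsilyloxy)-2-[(3E)-4,8-dimethylnona-3,7-dien-1-yl]-6,10,14,18-tetramethylicosa-2,6,10,14,18-pentaen-1-ol | CC(C)=CCC/C(C)=C/CC/C(=C\CC/C(C)=C/CC/C(C)=C/CC/C(C)=C/CC/C(C)=C/CO[Si](C)(C)C(C)(C)C)CO | intermediate
18 | (2E,6E,10E,14E,18E,22E)-1-(tert-butyldimethylsilyloxy)-19-[(tert-butyldiphenylsilyloxy)methyl]-3,7,11,15,23,27-hexamethyloctacosa-2,6,10,14,18,22,26-heptaene | CC(C)=CCC/C(C)=C/CC/C(=C\CC/C(C)=C/CC/C(C)=C/CC/C(C)=C/CC/C(C)=C/CO[Si](C)(C)C(C)(C)C)CO[Si](c1ccccc1)(c1ccccc1)C(C)(C)C | intermediate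
19 | (2E,6E,10E,14E,18E,22E)-19-[(tert-butyldiphenylsilyloxy)methyl]-3,7,11,15,23,27-hexamethyloctacosa-2,6,10,14,18,22,26-heptaen-1-ol | CC(C)=CCC/C(C)=C/CC/C(=C\CC/C(C)=C/CC/C(C)=C/CC/C(C)=C/CC/C(C)=C/CO)CO[Si](c1ccccc1)(c1ccccc1)C(C)(C)C | intermediate
20 | (2E,6E,10E,14E,18E,22E)-19-[(tert-butyldiphenylsilyloxy)methyl]-3,7,11,15,23,27-hexamethyloctacosa-2,6,10,14,18,22,26-heptaenal (key-step precursor) | CC(C)=CCC/C(C)=C/CC/C(=C\CC/C(C)=C/CC/C(C)=C/CC/C(C)=C/CC/C(C)=C/C=O)CO[Si](c1ccccc1)(c1ccccc1)C(C)(C)C | intermediate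
21 | 2,5-dihydroxybenzaldehyde | O=Cc1cc(O)ccc1O | starting material
22 | 5-(tert-butyldimethylsilyloxy)-2-hydroxybenzaldehyde (key-step precursor) | O=Cc1cc(O[Si](C)(C)C(C)(C)C)ccc1O | intermediate
23 | (2S)-6-(tert-butyldimethylsilyloxy)-2-methyl-2-[(3E,7E,11E,15E,19E)-16-[(tert-butyldiphenylsilyloxy)methyl]-4,8,12,20,24-pentamethylpentacosa-3,7,11,15,19,23-hexaen-1-yl]-2H-chromene-3-carbaldehyde (key-step product) | CC(C)=CCC/C(C)=C/CC/C(=C\CC/C(C)=C/CC/C(C)=C/CC/C(C)=C/CC[C@@]1(C)C(C=O)=Cc2cc(O[Si](C)(C)C(C)(C)C)ccc2O1)CO[Si](c1ccccc1)(c1ccccc1)C(C)(C)C | intermediate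
24 | (2S)-6-(tert-butyldimethylsilyloxy)-2-methyl-2-[(3E,7E,11E,15E,19E)-16-[(tert-butyldiphenylsilyloxy)methyl]-4,8,12,20,24-pentamethylpentacosa-3,7,11,15,19,23-hexaen-1-yl]-2H-chromene | CC(C)=CCC/C(C)=C/CC/C(=C\CC/C(C)=C/CC/C(C)=C/CC/C(C)=C/CC[C@@]1(C)C=Cc2cc(O[Si](C)(C)C(C)(C)C)ccc2O1)CO[Si](c1ccccc1)(c1ccccc1)C(C)(C)C | intermediate
25 | (2S)-2-[(3E,7E,11E,15E,19E)-16-(hydroxymethyl)-4,8,12,20,24-pentamethylpentacosa-3,7,11,15,19,23-hexaen-1-yl]-2-methyl-2H-chromen-6-ol | CC(C)=CCC/C(C)=C/CC/C(=C\CC/C(C)=C/CC/C(C)=C/CC/C(C)=C/CC[C@@]1(C)C=Cc2cc(O)ccc2O1)CO | target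

**Step count**
Total step count: 17.
Longest linear sequence: 13 steps (steps 1–5, 9–13, 15–17, from geranylgeraniol).

**Steps most likely to fail**

Step 15. What may go wrong: the dienamine may form its C–C bond at the γ-methyl carbon instead of the α-carbon and drain into a bridged lactol; turnover may be slow for the hindered β,β-disubstituted iminium ion; facial selectivity may be low or may erode because the oxygen addition is reversible. Fallback (sets out from 20 and 22, comes back at 24): the γ-pathway is taken on purpose. Under a diarylprolinol silyl ether with benzoic acid in toluene, the course reported for β-methyl long-chain enals is a vinylogous aldol addition of the cross-conjugated dienamine through its methyl carbon to the salicylaldehyde. The phenol then closes by 6-exo-trig oxa-Michael addition and the aldol hydroxyl traps the aldehyde, which would give the bridged lactol F1 (C2 already quaternary; the former methyl carbon is C3). Catalytic pyridinium p-toluenesulfonate in warm toluene would open the lactol and dehydrate the benzylic C4 alcohol to the 2-(2-oxoethyl)-2H-chromene F2. RhCl(PPh3)3 would then decarbonylate this saturated aldehyde at moderate temperature, turning the CH2CHO arm into the C2 methyl group of 24. The catalyst enantiomer is chosen for the 2S series.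

Step 16. What may go wrong: CO extrusion from the conjugated acyl–rhodium hydride may be slow, so that the temperature required allows reversible electrocyclic opening of the 3-formyl-2H-chromene and loss of configurational purity at C2; alkenes of the chain may migrate. Fallback (sets out from 20, comes back at 25): a route that never places a formyl group on ring B, at the price of a resolution. Enal 20 is condensed with commercial 4-(tert-butyldimethylsilyloxy)phenol F3 (PhB(OH)2, propionic acid, toluene, reflux with removal of water; ortho-quinone methide formation, then oxa-6π electrocyclisation), which should give the racemic bis-silyl chromene F4 directly. Bu4NF gives the racemic diol F5, and its enantiomers are separated by preparative HPLC on an amylose tris(3,5-dimethylphenylcarbamate) phase to give 25.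

Step 8. What may go wrong: the SN2 reaction of the weakly nucleophilic stabilised ylide with an unactivated primary iodide may be sluggish, transylidation may stay incomplete, and HI may be eliminated from 12. Fallback (sets out from 12, comes back at 15): the P–C bond is made last. Iodide 12 alkylates the lithium enolate of ethyl acetate (LiN(iPr)2, THF/DMPU, −78 °C) to ethyl (5E)-6,10-dimethylundeca-5,9-dienoate F6. Its lithium enolate is brominated with CBr4 to the 2-bromo ester F7. PPh3 in toluene at 90 °C gives the phosphonium bromide F8, and aqueous NaOH gives 15.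

Further compounds
F1 | step 15 | bridged lactol: (2S,4S)-6-(tert-butyldimethylsilyloxy)-2-(polyprenyl)chroman (chain as in 24) whose C2 carries a CH2–CH(OH)–O bridge to C4, anomeric mixture | CC(C)=CCC/C(C)=C/CC/C(=C\CC/C(C)=C/CC/C(C)=C/CC/C(C)=C/CC[C@@]12CC(O)O[C@@H](C1)c1cc(O[Si](C)(C)C(C)(C)C)ccc1O2)CO[Si](c1ccccc1)(c1ccccc1)C(C)(C)C
F2 | step 15 | 2-(2-oxoethyl)-2H-chromene: 24 with CH2CHO in place of the C2 methyl group (2R by the sequence rule, same spatial arrangement as 24) | CC(C)=CCC/C(C)=C/CC/C(=C\CC/C(C)=C/CC/C(C)=C/CC/C(C)=C/CC[C@@]1(CC=O)C=Cc2cc(O[Si](C)(C)C(C)(C)C)ccc2O1)CO[Si](c1ccccc1)(c1ccccc1)C(C)(C)C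
F3 | step 16 | 4-(tert-butyldimethylsilyloxy)phenol (purchased) | Oc1ccc(O[Si](C)(C)C(C)(C)C)cc1
F4 | step 16 | racemic bis-silyl chromene (racemate of 24) | CC(C)=CCC/C(C)=C/CC/C(=C\CC/C(C)=C/CC/C(C)=C/CC/C(C)=C/CCC1(C)C=Cc2cc(O[Si](C)(C)C(C)(C)C)ccc2O1)CO[Si](c1ccccc1)(c1ccccc1)C(C)(C)C
F5 | step 16 | racemic diol (racemate of 25) | CC(C)=CCC/C(C)=C/CC/C(=C\CC/C(C)=C/CC/C(C)=C/CC/C(C)=C/CCC1(C)C=Cc2cc(O)ccc2O1)CO
F6 | step 8 | ethyl (5E)-6,10-dimethylundeca-5,9-dienoate | CC(C)=CCC/C(C)=C/CCCC(=O)OCC
F7 | step 8 | ethyl (5E)-2-bromo-6,10-dimethylundeca-5,9-dienoate (racemic) | CC(C)=CCC/C(C)=C/CCC(Br)C(=O)OCC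
F8 | step 8 | [(5E)-1-ethoxy-6,10-dimethyl-1-oxoundeca-5,9-dien-2-yl]triphenylphosphonium bromide | CC(C)=CCC/C(C)=C/CCC(C(=O)OCC)[P+](c1ccccc1)(c1ccccc1)c1ccccc1.[Br-]
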